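The tetrahydrofuran ring of the target (furo[3,4-c]furanone numbering: C3a, C4, O5, C6, C6a) is disconnected as formaldehyde inserted into a cyclopropane. In one operation a Lewis acid-triggered formal (3+2) annulation joins the C4 methylene to ring-fusion carbon C3a and O5 to benzylic C6. The step exploits the electron-rich guaiacyl group on C6 as cation-stabilising donor and a carbonyl at C3 (later the syringyl carbinol carbon) as acceptor. The precursor is an all-cis 6-aryl-3-oxabicyclo[3.1.0]hexan-2-one from enantioselective intramolecular cyclopropanation of a (Z)-cinnamyl diazoacetate. Its lactone is the transposed isomer of the target lactone and is corrected by aryllithium addition, reduction and oxidative lactonisation.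

Key step: step 7

Remark: target locants follow furo[3,4-c]furan numbering (C1 lactone carbonyl, O2, C3 syringyl carbon, C3a, C4 methylene, O5, C6 guaiacyl carbon, C6a); TIPS = triisopropylsilyl; MEPY = methyl 2-oxopyrrolidine-5-carboxylate as bridging carboxamidate ligand.
Assumption: the sense of induction of Rh2(5R-MEPY)4 is assigned by analogy with simple (Z)-allylic diazoacetates; if 7 should form in the mirror-image series, Rh2(5S-MEPY)4 is used instead.

Step 1
Reactants: 1 vanillin (4-hydroxy-3-methoxybenzaldehyde)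
Product: 2 3-methoxy-4-(triisopropylsilyloxy)benzaldehyde
Conditions: TIPSCl, imidazole, DMF, rt
Reagents that add atoms: chlorotriisopropylsilane (TIPSCl), CC(C)[Si](Cl)(C(C)C)C(C)C
Why: Silylation of the phenol (substitution at silicon, imidazole as base and nucleophilic catalyst) masks the acidic OH as a robust, still strongly donating aryl silyl ether that should survive the base, hydride, carbenoid and Lewis acid steps.

Step 2
Reactants: 2 3-methoxy-4-(triisopropylsilyloxy)benzaldehyde
Product: 3 methyl (Z)-3-[3-methoxy-4-(triisopropylsilyloxy)phenyl]prop-2-enoate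
Conditions: (CF3CH2O)2P(O)CH2CO2Me, KN(SiMe3)2, 18-crown-6, THF, −78 °C
Reagents that add atoms: methyl bis(2,2,2-trifluoroethyl)phosphonoacetate, COC(=O)CP(=O)(OCC(F)(F)F)OCC(F)(F)F
Why: Still–Gennari variant of the Horner–Wadsworth–Emmons olefination, in which the electron-poor phosphonate under dissociating conditions eliminates fast from the kinetic adduct and should give the (Z)-cinnamate, the geometry that later places the aryl group endo on the cyclopropane.

Step 3
Reactants: 3 methyl (Z)-3-[3-methoxy-4-(triisopropylsilyloxy)phenyl]prop-2-enoate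
Product: 4 (Z)-3-[3-methoxy-4-(triisopropylsilyloxy)phenyl]prop-2-en-1-ol
Conditions: iBu2AlH (2.5 equiv), CH2Cl2, −78 °C
Reagents that add atoms: none
Why: 1,2-Reduction of the conjugated ester by the aluminium hydride (two hydride transfers through the aldehyde) should give the allylic alcohol with the (Z) double bond intact at low temperature.

Step 4
Reactants: 4 (Z)-3-[3-methoxy-4-(triisopropylsilyloxy)phenyl]prop-2-en-1-ol
Product: 5 (Z)-3-[3-methoxy-4-(triisopropylsilyloxy)phenyl]prop-2-en-1-yl bromoacetate
Conditions: BrCH2COBr, NaHCO3, MeCN, 0 °C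
Reagents that add atoms: bromoacetyl bromide, BrCC(Br)=O
Why: O-Acylation of the primary alcohol by the acid bromide, with solid NaHCO3 as a mild acid scavenger that avoids ionisation of the electron-rich allylic system.

Step 5
Reactants: 5 (Z)-3-[3-methoxy-4-(triisopropylsilyloxy)phenyl]prop-2-en-1-yl bromoacetate
Product: 6 (Z)-3-[3-methoxy-4-(triisopropylsilyloxy)phenyl]prop-2-en-1-yl diazoacetate
Conditions: TsNHNHTs, DBU, THF, 0 °C
Reagents that add atoms: N,N'-ditosylhydrazine, Cc1ccc(cc1)S(=O)(=O)NNS(=O)(=O)c1ccc(C)cc1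
Why: N-Alkylation of the ditosylhydrazine by the bromoacetate followed by two base-induced eliminations of sulfinate (Bamford–Stevens-type) should give the diazoacetate directly from the halide.

Step 6
Reactants: 6 (Z)-3-[3-methoxy-4-(triisopropylsilyloxy)phenyl]prop-2-en-1-yl diazoacetate
Product: 7 (1S,5R,6S)-6-[3-methoxy-4-(triisopropylsilyloxy)phenyl]-3-oxabicyclo[3.1.0]hexan-2-one (aryl endo, all-cis cyclopropane)
Conditions: Rh2(5R-MEPY)4 (1 mol %), CH2Cl2, reflux, slow addition of 6
Reagents that add atoms: none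
Why: Intramolecular cyclopropanation by the chiral rhodium carboxamidate carbenoid is stereospecific for the alkene geometry, so the (Z)-alkene should give the endo-aryl lactone, and the catalyst, a class that is highly enantioselective for (Z)-allylic diazoacetates, sets the absolute configuration of all three cyclopropane carbons by facial selection of the alkene.

Step 7
Reactants: 7 (1S,5R,6S)-6-[3-methoxy-4-(triisopropylsilyloxy)phenyl]-3-oxabicyclo[3.1.0]hexan-2-one
Product: 9 (3aR,4S,6aR)-4-[3-methoxy-4-(triisopropylsilyloxy)phenyl]tetrahydro-1H,3H-furo[3,4-c]furan-1-one, via oxocarbenium enolate 8 (not isolated)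
Conditions: (CH2O)n (5 equiv), Sc(OTf)3 (20 mol %), 4 Å molecular sieves, ClCH2CH2Cl, 40 °C
Reagents that add atoms: formaldehyde (charged as paraformaldehyde), C=O
Why: Proposed new method: Sc(OTf)3 on the lactone carbonyl polarises the cyclopropane bond C1–C6 of 7 (C1 alpha to the carbonyl, C6 benzylic with the donor aryl), formaldehyde oxygen attacks C6 anti to that bond with inversion to give oxocarbenium enolate 8, and the enolate carbon then adds to the oxocarbenium carbon in an intramolecular Mukaiyama-type aldol, so that the O–C(benzylic) and CH2–C(ring fusion) bonds form in one operation. The closest known reaction type is the Lewis acid-catalysed (3+2) annulation of 2-arylcyclopropane-1,1-dicarboxylates with aldehydes; new are the single lactone acceptor and formaldehyde as partner, which is defensible because the 4-silyloxy-3-methoxyphenyl group strongly stabilises positive charge at C6 and the endo aryl group adds strain that is released on opening. The tetrahydrofuran ring closes in the formally 5-(enolexo)-endo-trig mode common to all such aldehyde annulations (an enolate attacking an oxocarbenium ion tethered through its oxygen). The benzylic stereocentre is set by inversion at C6 of the endo-aryl cyclopropane, which puts the aryl group on the convex face, and a more ionised (benzylic cation) pathway should close through the less crowded exo transition state to the same epimer. The ring-fusion centre alpha to the carbonyl is dictated by the tether, since only the cis-fused 5,5-bicycle can form, and the second ring-fusion centre is carried over unchanged from 7. The step needs cleavage of C1–C6 rather than C5–C6, secured because only C1–C6 lies between donor and acceptor and overlaps with the carbonyl, and capture by formaldehyde ahead of proton loss to a styrene, secured by an excess of monomeric formaldehyde released from paraformaldehyde.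

Step 8
Reactants: 10 4-bromo-2,6-dimethoxyphenol
Product: 11 (4-bromo-2,6-dimethoxyphenoxy)triisopropylsilane
Conditions: TIPSCl, imidazole, DMF, 50 °C
Reagents that add atoms: chlorotriisopropylsilane (TIPSCl), CC(C)[Si](Cl)(C(C)C)C(C)C
Why: Silylation of the hindered phenol removes the acidic proton before halogen–metal exchange and gives the same protecting group as on the other aryl ring, so that one fluoride step frees both phenols at the end.

Step 9
Reactants: 9 (3aR,4S,6aR)-4-[3-methoxy-4-(triisopropylsilyloxy)phenyl]tetrahydro-1H,3H-furo[3,4-c]furan-1-one, 11 (4-bromo-2,6-dimethoxyphenoxy)triisopropylsilane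
Product: 14 [3,5-dimethoxy-4-(triisopropylsilyloxy)phenyl]{(3R,4R,5S)-4-(hydroxymethyl)-5-[3-methoxy-4-(triisopropylsilyloxy)phenyl]tetrahydrofuran-3-yl}methanone (drawn as the open hydroxy ketone; expected to rest largely as its cyclic hemiketal tautomer), via aryllithium 12 (not isolated), via lithium hemiketalate 13 (not isolated)
Conditions: 11, n-BuLi, THF, −78 °C; then 9, −78 °C; aq. NH4Cl
Reagents that add atoms: none
Why: Bromine–lithium exchange gives aryllithium 12, which should add only once to the lactone carbonyl because the tetrahedral alkoxide 13 persists at −78 °C, and protonation gives the hydroxy ketone, held cis at the enolisable ring carbon by its hemiketal tautomer.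

Step 10
Reactants: 14 [3,5-dimethoxy-4-(triisopropylsilyloxy)phenyl]{(3R,4R,5S)-4-(hydroxymethyl)-5-[3-methoxy-4-(triisopropylsilyloxy)phenyl]tetrahydrofuran-3-yl}methanone
Product: 15 (S)-[3,5-dimethoxy-4-(triisopropylsilyloxy)phenyl]{(3R,4R,5S)-4-(hydroxymethyl)-5-[3-methoxy-4-(triisopropylsilyloxy)phenyl]tetrahydrofuran-3-yl}methanol
Conditions: 2-methyl-CBS-oxazaborolidine (20 mol %) of the enantiomeric series that gives the (S)-carbinol, BH3·SMe2 (2.5 equiv), THF, −20 °C; MeOH quench
Reagents that add atoms: none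
Why: Corey–Bakshi–Shibata reduction, in which the chosen enantiomer of the oxazaborolidine–borane complex delivers hydride to the ketone face that gives the (S)-carbinol (aryl as the large group), a sense that should be reinforced by the Felkin–Anh preference of the alpha-branched ketone.

Step 11
Reactants: 15 (S)-[3,5-dimethoxy-4-(triisopropylsilyloxy)phenyl]{(3R,4R,5S)-4-(hydroxymethyl)-5-[3-methoxy-4-(triisopropylsilyloxy)phenyl]tetrahydrofuran-3-yl}methanol
Product: 18 (3S,3aR,6S,6aS)-3-[3,5-dimethoxy-4-(triisopropylsilyloxy)phenyl]-6-[3-methoxy-4-(triisopropylsilyloxy)phenyl]tetrahydro-1H,3H-furo[3,4-c]furan-1-one, via hydroxy aldehyde 16 (not isolated), via lactol 17 (not isolated)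
Conditions: TEMPO (20 mol %), PhI(OAc)2 (2.5 equiv), CH2Cl2, rt
Reagents that add atoms: none
Why: Oxoammonium oxidation is faster at the primary alcohol, the aldehyde 16 is trapped by the benzylic hydroxyl as lactol 17 and this is oxidised on to the lactone, so the aryl carbinol oxygen should become the ring oxygen of the target lactone without change at any stereocentre.

Step 12
Reactants: 18 (3S,3aR,6S,6aS)-3-[3,5-dimethoxy-4-(triisopropylsilyloxy)phenyl]-6-[3-methoxy-4-(triisopropylsilyloxy)phenyl]tetrahydro-1H,3H-furo[3,4-c]furan-1-one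
Product: 19 (3S,3aR,6S,6aS)-3-(4-hydroxy-3,5-dimethoxyphenyl)-6-(4-hydroxy-3-methoxyphenyl)tetrahydro-1H,3H-furo[3,4-c]furan-1-one (target)
Conditions: Bu4NF, AcOH, THF, 0 °C
Reagents that add atoms: none
Why: Fluoride cleaves both aryl silyl ethers (strong Si–F bond), and the acetic acid buffer keeps the liberated phenols protonated so that quinone methide formation and epimerisation at the two benzylic C–O carbons should be avoided.

Compound list

1 | vanillin (4-hydroxy-3-methoxybenzaldehyde) | COc1cc(C=O)ccc1O | starting material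
2 | 3-methoxy-4-(triisopropylsilyloxy)benzaldehyde | COc1cc(C=O)ccc1O[Si](C(C)C)(C(C)C)C(C)C | intermediate
3 | methyl (Z)-3-[3-methoxy-4-(triisopropylsilyloxy)phenyl]prop-2-enoate | COC(=O)/C=C\c1ccc(O[Si](C(C)C)(C(C)C)C(C)C)c(OC)c1 | intermediate
4 | (Z)-3-[3-methoxy-4-(triisopropylsilyloxy)phenyl]prop-2-en-1-ol | OC/C=C\c1ccc(O[Si](C(C)C)(C(C)C)C(C)C)c(OC)c1 | intermediate
5 | (Z)-3-[3-methoxy-4-(triisopropylsilyloxy)phenyl]prop-2-en-1-yl bromoacetate | BrCC(=O)OC/C=C\c1ccc(O[Si](C(C)C)(C(C)C)C(C)C)c(OC)c1 | intermediate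
6 | (Z)-3-[3-methoxy-4-(triisopropylsilyloxy)phenyl]prop-2-en-1-yl diazoacetate | [N-]=[N+]=CC(=O)OC/C=C\c1ccc(O[Si](C(C)C)(C(C)C)C(C)C)c(OC)c1 | intermediate
7 | (1S,5R,6S)-6-[3-methoxy-4-(triisopropylsilyloxy)phenyl]-3-oxabicyclo[3.1.0]hexan-2-one (endo aryl) | O=C1OC[C@@H]2[C@H](c3ccc(O[Si](C(C)C)(C(C)C)C(C)C)c(OC)c3)[C@H]12 | intermediate
8 | oxocarbenium enolate, (4R)-4-{(S)-[3-methoxy-4-(triisopropylsilyloxy)phenyl](methyleneoxonio)methyl}-4,5-dihydrofuran-2-olate, scandium-bound in the flask and drawn as the free zwitterion (not isolated) | [O-]C1=C[C@H](CO1)[C@@H](c2ccc(O[Si](C(C)C)(C(C)C)C(C)C)c(OC)c2)[O+]=C | intermediate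
9 | (3aR,4S,6aR)-4-[3-methoxy-4-(triisopropylsilyloxy)phenyl]tetrahydro-1H,3H-furo[3,4-c]furan-1-one | O=C1OC[C@@H]2[C@@H](c3ccc(O[Si](C(C)C)(C(C)C)C(C)C)c(OC)c3)OC[C@H]12 | intermediate
10 | 4-bromo-2,6-dimethoxyphenol | COc1cc(Br)cc(OC)c1O | starting material
11 | (4-bromo-2,6-dimethoxyphenoxy)triisopropylsilane | COc1cc(Br)cc(OC)c1O[Si](C(C)C)(C(C)C)C(C)C | intermediate
12 | aryllithium, [3,5-dimethoxy-4-(triisopropylsilyloxy)phenyl]lithium (not isolated) | [Li]c1cc(OC)c(O[Si](C(C)C)(C(C)C)C(C)C)c(OC)c1 | intermediate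
13 | lithium hemiketalate, lithium (3aR,4S,6aR)-1-[3,5-dimethoxy-4-(triisopropylsilyloxy)phenyl]-4-[3-methoxy-4-(triisopropylsilyloxy)phenyl]tetrahydro-1H,3H-furo[3,4-c]furan-1-olate, both epimers at C1 (not isolated) | [Li]OC1(c3cc(OC)c(O[Si](C(C)C)(C(C)C)C(C)C)c(OC)c3)OC[C@@H]2[C@@H](c3ccc(O[Si](C(C)C)(C(C)C)C(C)C)c(OC)c3)OC[C@H]12 | intermediate
14 | [3,5-dimethoxy-4-(triisopropylsilyloxy)phenyl]{(3R,4R,5S)-4-(hydroxymethyl)-5-[3-methoxy-4-(triisopropylsilyloxy)phenyl]tetrahydrofuran-3-yl}methanone (open form of the hemiketal) | OC[C@@H]1[C@@H](c2ccc(O[Si](C(C)C)(C(C)C)C(C)C)c(OC)c2)OC[C@@H]1C(=O)c1cc(OC)c(O[Si](C(C)C)(C(C)C)C(C)C)c(OC)c1 | intermediate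
15 | (S)-[3,5-dimethoxy-4-(triisopropylsilyloxy)phenyl]{(3R,4R,5S)-4-(hydroxymethyl)-5-[3-methoxy-4-(triisopropylsilyloxy)phenyl]tetrahydrofuran-3-yl}methanol | OC[C@@H]1[C@@H](c2ccc(O[Si](C(C)C)(C(C)C)C(C)C)c(OC)c2)OC[C@@H]1[C@H](O)c1cc(OC)c(O[Si](C(C)C)(C(C)C)C(C)C)c(OC)c1 | intermediate
16 | hydroxy aldehyde, (2S,3S,4R)-4-{(S)-[3,5-dimethoxy-4-(triisopropylsilyloxy)phenyl](hydroxy)methyl}-2-[3-methoxy-4-(triisopropylsilyloxy)phenyl]tetrahydrofuran-3-carbaldehyde (not isolated) | O=C[C@@H]1[C@@H](c2ccc(O[Si](C(C)C)(C(C)C)C(C)C)c(OC)c2)OC[C@@H]1[C@H](O)c1cc(OC)c(O[Si](C(C)C)(C(C)C)C(C)C)c(OC)c1 | intermediate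
17 | lactol, (3S,3aR,6S,6aS)-3-[3,5-dimethoxy-4-(triisopropylsilyloxy)phenyl]-6-[3-methoxy-4-(triisopropylsilyloxy)phenyl]tetrahydro-1H,3H-furo[3,4-c]furan-1-ol, both anomers (not isolated) | COc1cc([C@H]2OC[C@H]3[C@@H]2C(O)O[C@@H]3c2cc(OC)c(O[Si](C(C)C)(C(C)C)C(C)C)c(OC)c2)ccc1O[Si](C(C)C)(C(C)C)C(C)C | intermediate
18 | (3S,3aR,6S,6aS)-3-[3,5-dimethoxy-4-(triisopropylsilyloxy)phenyl]-6-[3-methoxy-4-(triisopropylsilyloxy)phenyl]tetrahydro-1H,3H-furo[3,4-c]furan-1-one | COc1cc([C@H]2OC[C@H]3[C@@H]2C(=O)O[C@@H]3c2cc(OC)c(O[Si](C(C)C)(C(C)C)C(C)C)c(OC)c2)ccc1O[Si](C(C)C)(C(C)C)C(C)C | intermediate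
19 | (3S,3aR,6S,6aS)-3-(4-hydroxy-3,5-dimethoxyphenyl)-6-(4-hydroxy-3-methoxyphenyl)tetrahydro-1H,3H-furo[3,4-c]furan-1-one | COc1cc([C@H]2OC[C@H]3[C@@H]2C(=O)O[C@@H]3c2cc(OC)c(O)c(OC)c2)ccc1O | target

Total step count: 12. Longest linear sequence: 11 (steps 1 to 7 and 9 to 12; step 8 is the side branch).

Steps most likely to fail

Step 7 (key step, proposed new method). The single lactone acceptor may not activate the cyclopropane enough, or the opened intermediate may lose a proton to give a styrene instead of being captured by formaldehyde. The fallback adds a second acceptor so that the step becomes the established Lewis acid-catalysed (3+2) annulation of aryl cyclopropane-1,1-dicarbonyl compounds with aldehydes. Setting out from alcohol 4, acylation with methyl malonyl chloride and pyridine would give methyl (Z)-3-[3-methoxy-4-(triisopropylsilyloxy)phenyl]prop-2-en-1-yl malonate F1. Regitz diazo transfer (4-acetamidobenzenesulfonyl azide, Et3N) would give the diazomalonate F2. Intramolecular cyclopropanation with the monovalent copper salt CuOTf and a chiral bis(oxazoline) ligand, followed by recrystallisation to upgrade the enantiomeric purity, would give the 1-methoxycarbonyl analogue of 7 with the aryl group endo, methyl 6-aryl-2-oxo-3-oxabicyclo[3.1.0]hexane-1-carboxylate F3. Sc(OTf)3 and paraformaldehyde would then give, with the same inversion at the benzylic carbon, the 6a-methoxycarbonyl derivative of 9, F4. Krapcho demethoxycarbonylation (LiCl, wet DMSO, 140 °C) removes the extra ester, protonation being possible only to the cis-fused bicycle, and the route is rejoined at 9.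

Step 10. Facial selectivity at the ketone may be poor, because the aryl group and the alpha-branched ring carbon are of similar size for the oxazaborolidine and the hemiketal tautomer may divert borane. The fallback replaces kinetic reagent control by thermodynamic control. Setting out from 14, unselective reduction with NaBH4 in MeOH would give 15 mixed with its carbinol epimer, the (R)-carbinol diol F5. The mixture is carried through the oxidation of step 11 to 18 and its C3 epimer, the (3R,3aR,6S,6aS) lactone F6. Treatment of this mixture with CF3CO2H in CH2Cl2 should equilibrate the benzylic lactone carbon by reversible ionisation of its C–O bond (cation stabilised by the 4-silyloxy-3,5-dimethoxyphenyl ring) towards the more stable exo-aryl, trans lactone, and the route is rejoined at 18.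

Step 9. The basic aryllithium may enolise lactone 9 (with beta-elimination of ring oxygen O5 from the enolate), or a second equivalent may add to the released ketone. The fallback separates ring opening from aryl addition. Setting out from 9, MeNH(OMe)·HCl and AlMe3 would open the lactone to the hydroxy Weinreb amide, (3R,4R,5S)-4-(hydroxymethyl)-N-methoxy-N-methyl-5-[3-methoxy-4-(triisopropylsilyloxy)phenyl]tetrahydrofuran-3-carboxamide F7. Immediate capping with Et3SiCl and imidazole would give the triethylsilyl ether F8. Aryllithium 12 (or the less basic Grignard reagent from 11) should add once through the stable N-methoxy chelate to give the silyl-protected ketone F9. Pyridinium p-toluenesulfonate in MeOH removes the triethylsilyl group while leaving the aryl triisopropylsilyl ethers, any epimerisation alpha to the ketone being corrected because only the cis isomer closes to the hemiketal, and the route is rejoined at 14.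

Further compounds

F1 | step 7 | methyl (Z)-3-[3-methoxy-4-(triisopropylsilyloxy)phenyl]prop-2-en-1-yl malonate | COC(=O)CC(=O)OC/C=C\c1ccc(O[Si](C(C)C)(C(C)C)C(C)C)c(OC)c1
F2 | step 7 | methyl (Z)-3-[3-methoxy-4-(triisopropylsilyloxy)phenyl]prop-2-en-1-yl diazomalonate | COC(=O)C(=[N+]=[N-])C(=O)OC/C=C\c1ccc(O[Si](C(C)C)(C(C)C)C(C)C)c(OC)c1
F3 | step 7 | methyl 6-[3-methoxy-4-(triisopropylsilyloxy)phenyl]-2-oxo-3-oxabicyclo[3.1.0]hexane-1-carboxylate, aryl endo, same absolute sense as 7 | O=C1OC[C@@H]2[C@H](c3ccc(O[Si](C(C)C)(C(C)C)C(C)C)c(OC)c3)[C@]12C(=O)OC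
F4 | step 7 | methyl 6-[3-methoxy-4-(triisopropylsilyloxy)phenyl]-3-oxotetrahydro-1H,3H-furo[3,4-c]furan-3a-carboxylate, the 6a-methoxycarbonyl derivative of 9 in the numbering of 9 | O=C1OC[C@@H]2[C@@H](c3ccc(O[Si](C(C)C)(C(C)C)C(C)C)c(OC)c3)OC[C@]12C(=O)OC
F5 | step 10 | (R)-[3,5-dimethoxy-4-(triisopropylsilyloxy)phenyl]{(3R,4R,5S)-4-(hydroxymethyl)-5-[3-methoxy-4-(triisopropylsilyloxy)phenyl]tetrahydrofuran-3-yl}methanol | OC[C@@H]1[C@@H](c2ccc(O[Si](C(C)C)(C(C)C)C(C)C)c(OC)c2)OC[C@@H]1[C@@H](O)c1cc(OC)c(O[Si](C(C)C)(C(C)C)C(C)C)c(OC)c1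
F6 | step 10 | (3R,3aR,6S,6aS)-3-[3,5-dimethoxy-4-(triisopropylsilyloxy)phenyl]-6-[3-methoxy-4-(triisopropylsilyloxy)phenyl]tetrahydro-1H,3H-furo[3,4-c]furan-1-one | COc1cc([C@H]2OC[C@H]3[C@@H]2C(=O)O[C@H]3c2cc(OC)c(O[Si](C(C)C)(C(C)C)C(C)C)c(OC)c2)ccc1O[Si](C(C)C)(C(C)C)C(C)C
F7 | step 9 | (3R,4R,5S)-4-(hydroxymethyl)-N-methoxy-N-methyl-5-[3-methoxy-4-(triisopropylsilyloxy)phenyl]tetrahydrofuran-3-carboxamide | OC[C@@H]1[C@@H](c2ccc(O[Si](C(C)C)(C(C)C)C(C)C)c(OC)c2)OC[C@@H]1C(=O)N(C)OC
F8 | step 9 | (3R,4R,5S)-N-methoxy-N-methyl-5-[3-methoxy-4-(triisopropylsilyloxy)phenyl]-4-[(triethylsilyloxy)methyl]tetrahydrofuran-3-carboxamide | CC[Si](CC)(CC)OC[C@@H]1[C@@H](c2ccc(O[Si](C(C)C)(C(C)C)C(C)C)c(OC)c2)OC[C@@H]1C(=O)N(C)OC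
F9 | step 9 | [3,5-dimethoxy-4-(triisopropylsilyloxy)phenyl]{(3R,4R,5S)-5-[3-methoxy-4-(triisopropylsilyloxy)phenyl]-4-[(triethylsilyloxy)methyl]tetrahydrofuran-3-yl}methanone | CC[Si](CC)(CC)OC[C@@H]1[C@@H](c2ccc(O[Si](C(C)C)(C(C)C)C(C)C)c(OC)c2)OC[C@@H]1C(=O)c1cc(OC)c(O[Si](C(C)C)(C(C)C)C(C)C)c(OC)c1
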